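**Strategy.** The plan rests on making the C9–C10 bond of the cyclopropane last. In a norbornane with bridgeheads C6 and C8, a phenylsulfonyl carbanion at C9 opens an exo C10–C11 epoxide, so that one step closes the three-membered ring C8–C9–C10, makes C10 quaternary and releases the C11 carbinol that the target carries next to C10 on the cage fused to ring A. The epoxide precursor already holds C3–O and C15 as a γ-lactone bridging ring A and the C4 oxygen as a silyl ether; it comes from an intramolecular Diels–Alder reaction of a masked 1,3-disubstituted cyclopentadiene with an (E)-α-(phenylsulfonylmethylene) lactone.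

Key step: step 11

Numbering used throughout (target numbering): C1 is the quaternary carbon bearing C15 (the CH2OAc carbon); ring A is C1–C2–C3–C4–C5–C6 (C3 CHOAc, C4 CHOH, C5 CMe2); C6 is the cage apex; C7 is the methylene bridge; the cyclopropane is C8 (on C7), C9 (on C1) and C10 (methyl-bearing); C11 (CHOAc) joins C10 to C6.

Remarks on the chemistry:
- The cyclopentadiene is carried through steps 1–8 as a tertiary allylic silyl ether, because a free cyclopentadiene would not survive the enolate, epoxidation and sulfonylation chemistry. Its carbinol carbon (later C6) is racemic, so 3–18 are epimer pairs at that centre once C3/C4 are set; the centre is erased in step 9 and is left undefined in the SMILES.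
- Compounds 21 and 22 are drawn so that every stereocentre maps onto the target: C15 exo and C2 endo at C1, PhSO2 endo at C9 in 21, epoxide oxygen exo. Compared with a precursor lacking the C3 oxygen, they carry C3–O and C15 as a lactone, so no oxidation or reduction at C3/C4 is needed after the key step.
- Assumption: the vinylzinc addition in step 3 follows the Si-face preference that (−)-MIB [(2S)-3-exo-morpholinoisoborneol] shows in dialkylzinc additions.

## Route

Step 1
Reactants: 1 isobutyronitrile; 2 3-methylcyclopent-2-en-1-one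
Product: 4 2-methyl-2-[3-methyl-1-(triethylsilyloxy)cyclopent-2-en-1-yl]propanenitrile (racemic), via lithium alkoxide 3 (not isolated)
Conditions: LiN(iPr)2 (1.05 equiv), THF, −78 °C; 2; then Et3SiOTf (1.2 equiv), −78 → 0 °C
Reagents that add atoms: triethylsilyl trifluoromethanesulfonate, CC[Si](CC)(CC)OS(=O)(=O)C(F)(F)F
Why: Carbonyl 1,2-addition of the α-lithiated nitrile to the enone (conjugate addition is disfavoured by the β-methyl group) followed by O-silylation of the lithium alkoxide traps the tertiary allylic alcohol as a base-stable precursor of the cyclopentadiene; its carbinol carbon is a racemic stereocentre that is erased later.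

Step 2
Reactants: 4 2-methyl-2-[3-methyl-1-(triethylsilyloxy)cyclopent-2-en-1-yl]propanenitrile
Product: 6 2-methyl-2-[3-methyl-1-(triethylsilyloxy)cyclopent-2-en-1-yl]propanal, via aldimine 5 (not isolated)
Conditions: iBu2AlH (1.3 equiv), CH2Cl2, −78 → −20 °C; KNaC4H4O6 (aq), then pH 5 buffer, 0 °C
Reagents that add atoms: water, O
Why: Partial reduction of a nitrile by iBu2AlH stops at the N-aluminated imine, which hydrolyses on buffered work-up to the neopentyl aldehyde without touching the silyl ether or the ring alkene.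

Step 3
Reactants: 6 2-methyl-2-[3-methyl-1-(triethylsilyloxy)cyclopent-2-en-1-yl]propanal; 7 vinylmagnesium bromide
Product: 8 (3S)-4-methyl-4-[3-methyl-1-(triethylsilyloxy)cyclopent-2-en-1-yl]pent-1-en-3-ol
Conditions: 7 (2.4 equiv), ZnCl2 (1.2 equiv), THF–dioxane, magnesium salts filtered off to give (CH2=CH)2Zn; (−)-MIB (10 mol%), PhMe, 0 °C; NH4Cl (aq)
Reagents that add atoms: none
Why: Catalytic enantioselective addition of an alkenylzinc reagent to an aldehyde under amino-alcohol ligand control should deliver the vinyl group to the Si face of this pivaldehyde-like carbonyl and so set C4 (S in 8; the same spatial arrangement is R in the target by a change of priorities).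

Step 4
Reactants: 8 (3S)-4-methyl-4-[3-methyl-1-(triethylsilyloxy)cyclopent-2-en-1-yl]pent-1-en-3-ol
Product: 9 (1R)-2-methyl-2-[3-methyl-1-(triethylsilyloxy)cyclopent-2-en-1-yl]-1-[(2S)-oxiran-2-yl]propan-1-ol
Conditions: Ti(OiPr)4 (0.3 equiv), D-(−)-diisopropyl tartrate (0.36 equiv), t-BuOOH (2 equiv), 4 Å MS, CH2Cl2, −20 °C
Reagents that add atoms: tert-butyl hydroperoxide, CC(C)(C)OO
Why: Sharpless asymmetric epoxidation of a secondary allylic alcohol in its matched, fast-reacting pairing: the titanium-bound C4 alkoxide directs oxygen to one face of the vinyl group, which should give the erythro (anti) epoxy alcohol and set C3, while any minor enantiomer of 8 reacts slowly and is left behind and the silylated ring alkene, lacking a directing hydroxyl, is not attacked.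

Step 5
Reactants: 9 (1R)-2-methyl-2-[3-methyl-1-(triethylsilyloxy)cyclopent-2-en-1-yl]-1-[(2S)-oxiran-2-yl]propan-1-ol
Product: 10 triisopropylsilyl ether of 9 at the C4 oxygen
Conditions: iPr3SiOTf (1.3 equiv), 2,6-lutidine (2 equiv), CH2Cl2, −78 → 0 °C
Reagents that add atoms: triisopropylsilyl trifluoromethanesulfonate, CC(C)[Si](C(C)C)(C(C)C)OS(=O)(=O)C(F)(F)F
Why: Silyl triflate silylation under a hindered pyridine base protects the C4 hydroxyl without Payne rearrangement of the epoxy alcohol; the triisopropylsilyl group is chosen because it should not migrate to the neighbouring C3 alkoxide formed in step 6 and survives the acid of step 9.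

Step 6
Reactants: 10 triisopropylsilyl ether of 9; 11 acetic acid
Product: 13 (5S)-5-{(1R)-2-methyl-2-[3-methyl-1-(triethylsilyloxy)cyclopent-2-en-1-yl]-1-(triisopropylsilyloxy)propyl}oxolan-2-one, via hydroxy acid 12 (not isolated)
Conditions: 11 (3 equiv), LiN(iPr)2 (6 equiv), THF, 0 °C; 10, DMPU, 45 °C; AcOH (to neutrality), 0 °C, aqueous work-up; PhMe, 60 °C
Reagents that add atoms: none
Why: The dianion of acetic acid opens the terminal epoxide at its CH2 carbon C2 (SN2 epoxide opening by a carboxylate enolate, C3 untouched), and the γ-hydroxy acid lactonises on warming, which places C15 and the C3 oxygen in one five-membered ring.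

Step 7
Reactants: 13 lactone; 14 methyl formate
Product: 16 3-[(4-methylphenylsulfonyloxy)methylene] derivative of 13 (E/Z mixture at C1=C9), via hydroxymethylene lactone 15 (not isolated)
Conditions: LiN(iPr)2 (1.2 equiv), THF, −78 °C; 14 (3 equiv), −78 → 0 °C; then TsCl (1.5 equiv), 0 °C
Reagents that add atoms: 4-methylbenzenesulfonyl chloride, Cc1ccc(cc1)S(=O)(=O)Cl
Why: Claisen-type formylation of the lactone enolate at C1, its only enolisable position, gives the lithium enolate of the α-formyl lactone, which is O-sulfonylated in the same flask to an enol tosylate set up for substitution at C9.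

Step 8
Reactants: 16 enol tosylate; 17 sodium benzenesulfinate
Product: 18 (3E,5S)-3-[(phenylsulfonyl)methylene]-5-{(1R)-2-methyl-2-[3-methyl-1-(triethylsilyloxy)cyclopent-2-en-1-yl]-1-(triisopropylsilyloxy)propyl}oxolan-2-one
Conditions: 17 (1.5 equiv), DMF, 20 °C
Reagents that add atoms: none
Why: Addition–elimination (nucleophilic vinylic substitution) of the sulfinate sulfur at C9 of the β-tosyloxy enoate expels tosylate under neutral conditions and should give the β-sulfonyl alkylidene lactone as the (E) isomer with the sulfone anti to the carbonyl; any (Z) isomer converges later because C9 is deprotonated in step 11.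

Step 9
Reactants: 18 (E)-α-(phenylsulfonylmethylene) lactone
Product: 20 norbornene lactone sulfone (C1–C6 and C8–C9 bonds formed; bridgeheads C6 and C8; C10(Me)=C11 alkene; C15 carbonyl exo and C2 endo at C1; PhSO2 endo at C9), via cyclopentadiene 19 (not isolated)
Conditions: TsOH·H2O (10 mol%), PhMe, 50 °C; NaHCO3 (solid), filter; PhMe (0.005 M), BHT, 110 °C
Reagents that add atoms: none
Why: Acid-catalysed E1 loss of triethylsilanol from the tertiary allylic ether gives the cyclopentadiene, whose tautomers interconvert by 1,5-hydrogen shifts so that only the 1-substituted isomer can reach the dienophile in an intramolecular Diels–Alder reaction closing ring A and the norbornene; the lactone forces the new C1–C6 bond onto the face of the C4 arm, the carbonyl C15 should take the exo position usual for s-cis α-alkylidene lactones (the sp2 carbon C11 rather than the C7 methylene then lies over ring A) with C2 and the (E) sulfone endo, and suprafacial addition sets C1, C6, C8 and C9 with the C4 silyloxy group equatorial.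

Step 10
Reactants: 20 norbornene lactone sulfone
Product: 21 exo-10,11-epoxide of 20
Conditions: mCPBA (1.5 equiv), NaHCO3, CH2Cl2, 0 → 20 °C
Reagents that add atoms: 3-chloroperoxybenzoic acid, OOC(=O)c1cccc(Cl)c1
Why: Prilezhaev epoxidation of the trisubstituted norbornene C10=C11 from the exo face, the endo face being covered by C2 and the endo sulfone, sets C10 and C11 with oxygen on the C7 side, while the sulfone and lactone are inert to the peracid.

Step 11
Reactants: 21 exo-epoxy norbornane lactone sulfone
Product: 22 nortricyclanol lactone sulfone (cyclopropane C8–C9–C10; PhSO2 on C9; free C11–OH)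
Conditions: LiN(iPr)2 (1.3 equiv), THF, −78 → 0 °C; AcOH
Reagents that add atoms: none
Why: Deprotonation of the exo C9–H next to the sulfone gives a configurationally mobile α-sulfonyl carbanion whose endo lobe lies about 2.5 Å from C10 and anti to the exo C10–O bond; it displaces the epoxide oxygen at the tertiary carbon in an intramolecular SN2 opening that forms C9–C10 and the C11 lithium alkoxide. The closest known reaction type is the base-induced cyclisation of exo-epoxynorbornanes bearing a carbanion-stabilising group to nortricyclanols, a 1,3-elimination of the kind used to make cyclopropanes from γ,δ-epoxy sulfones. The cyclopropane C8–C9–C10 is closed in the 3-exo-tet mode. C10 becomes quaternary with inversion, dictated by backside attack from the endo face; C9 becomes a cage stereocentre whose configuration the tricyclic framework fixes; C11 keeps the oxygen placed by the exo epoxidation. The step needs attack at C10 and not at C11, which is secured because a C9–C11 bond would give a bridged cyclobutane, and it needs the base to spare the lactone, which is secured by the quaternary C1 (no α-hydrogen, hindered carbonyl), a non-nucleophilic amide base and C9–H being the only acidic C–H.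

Step 12
Reactants: 22 nortricyclanol lactone sulfone
Product: 23 C3,C11,C15-triol C9-sulfone with C4–OSi(iPr)3
Conditions: LiAlH4 (3 equiv), THF, 0 → 20 °C; NaOH (aq) work-up
Reagents that add atoms: none
Why: Hydride reduction of the lactone by LiAlH4 gives the C15 primary alcohol and the axial C3 alcohol in one operation with the C3 configuration already fixed, the aryl sulfone and the silyl ether being stable under these conditions.

Step 13
Reactants: 23 triol sulfone
Product: 24 C3,C11,C15-triol with C4–OSi(iPr)3 (C9–H)
Conditions: Na/Hg (6% Na, 6 equiv), Na2HPO4, MeOH–THF, −20 → 0 °C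
Reagents that add atoms: none
Why: Reductive desulfonylation by electron transfer from sodium amalgam cleaves the C9–S bond and methanol protonates the cyclopropyl anion, the cage allowing only one configuration at C9, while the phosphate buffer keeps the medium from turning strongly basic.

Step 14
Reactants: 24 silyl-protected triol
Product: 25 C3,C4,C11,C15-tetraol
Conditions: Bu4NF (3 equiv), THF, 60 °C
Reagents that add atoms: none
Why: Fluoride-induced desilylation, driven by Si–F bond formation, frees the neopentyl C4 hydroxyl.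

Step 15
Reactants: 25 tetraol
Product: 28 CNP0197219.1 (C3,C11,C15-triacetate with free C4–OH), via orthoester diol 26 (not isolated), via orthoester diacetate 27 (not isolated)
Conditions: MeC(OMe)3 (1.3 equiv), CSA (5 mol%), CH2Cl2, 20 °C; then Ac2O, pyridine, DMAP, 20 → 40 °C; then AcOH–H2O (4:1), 20 °C
Reagents that add atoms: trimethyl orthoacetate, COC(C)(OC)OC; acetic anhydride, CC(=O)OC(C)=O; water, O
Why: Acid-catalysed orthoester exchange ties the cis C3/C4 diol as a five-membered cyclic orthoester, acylation then esterifies the C15 and C11 hydroxyls, and mild aqueous acid opens the orthoester through a dioxolan-2-ylium ion and its hemi-orthoester to the axial C3 acetate with the equatorial C4 hydroxyl free (the usual regiochemistry of orthoester hydrolysis on six-membered rings), so the target needs no further differentiation of the hydroxyls.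

## Compound list

1 | isobutyronitrile | CC(C)C#N | starting material
2 | 3-methylcyclopent-2-en-1-one | CC1=CC(=O)CC1 | starting material
3 | lithium 1-(2-cyanopropan-2-yl)-3-methylcyclopent-2-en-1-olate (not isolated) | [Li+].[O-]C1(C=C(C)CC1)C(C)(C)C#N | intermediate
4 | 2-methyl-2-[3-methyl-1-(triethylsilyloxy)cyclopent-2-en-1-yl]propanenitrile (racemic) | CC[Si](CC)(CC)OC1(C=C(C)CC1)C(C)(C)C#N | intermediate
5 | 2-methyl-2-[3-methyl-1-(triethylsilyloxy)cyclopent-2-en-1-yl]propan-1-imine (formed as its N-aluminium derivative, not isolated) | CC[Si](CC)(CC)OC1(C=C(C)CC1)C(C)(C)C=N | intermediate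
6 | 2-methyl-2-[3-methyl-1-(triethylsilyloxy)cyclopent-2-en-1-yl]propanal | CC[Si](CC)(CC)OC1(C=C(C)CC1)C(C)(C)C=O | intermediate
7 | vinylmagnesium bromide | C=C[Mg]Br | starting material
8 | (3S)-4-methyl-4-[3-methyl-1-(triethylsilyloxy)cyclopent-2-en-1-yl]pent-1-en-3-ol | C=C[C@H](O)C(C)(C)C1(O[Si](CC)(CC)CC)C=C(C)CC1 | intermediate
9 | (1R)-2-methyl-2-[3-methyl-1-(triethylsilyloxy)cyclopent-2-en-1-yl]-1-[(2S)-oxiran-2-yl]propan-1-ol (erythro) | C1[C@H](O1)[C@H](O)C(C)(C)C1(O[Si](CC)(CC)CC)C=C(C)CC1 | intermediate
10 | triisopropylsilyl ether of 9 | C1[C@H](O1)[C@H](O[Si](C(C)C)(C(C)C)C(C)C)C(C)(C)C1(O[Si](CC)(CC)CC)C=C(C)CC1 | intermediate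
11 | acetic acid | CC(=O)O | starting material
12 | (4S,5R)-4-hydroxy-6-methyl-6-[3-methyl-1-(triethylsilyloxy)cyclopent-2-en-1-yl]-5-(triisopropylsilyloxy)heptanoic acid (not isolated) | OC(=O)CC[C@H](O)[C@H](O[Si](C(C)C)(C(C)C)C(C)C)C(C)(C)C1(O[Si](CC)(CC)CC)C=C(C)CC1 | intermediate
13 | (5S)-5-{(1R)-2-methyl-2-[3-methyl-1-(triethylsilyloxy)cyclopent-2-en-1-yl]-1-(triisopropylsilyloxy)propyl}oxolan-2-one | O=C1CC[C@H](O1)[C@H](O[Si](C(C)C)(C(C)C)C(C)C)C(C)(C)C1(O[Si](CC)(CC)CC)C=C(C)CC1 | intermediate
14 | methyl formate | COC=O | starting material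
15 | 3-(hydroxymethylene) derivative of 13 (formed as its lithium enolate, not isolated) | O=C1C(=CO)C[C@H](O1)[C@H](O[Si](C(C)C)(C(C)C)C(C)C)C(C)(C)C1(O[Si](CC)(CC)CC)C=C(C)CC1 | intermediate
16 | 3-[(4-methylphenylsulfonyloxy)methylene] derivative of 13 (E/Z) | O=C1C(=COS(=O)(=O)c2ccc(C)cc2)C[C@H](O1)[C@H](O[Si](C(C)C)(C(C)C)C(C)C)C(C)(C)C1(O[Si](CC)(CC)CC)C=C(C)CC1 | intermediate
17 | sodium benzenesulfinate | [Na+].[O-]S(=O)c1ccccc1 | starting material
18 | (3E,5S)-3-[(phenylsulfonyl)methylene]-5-{(1R)-2-methyl-2-[3-methyl-1-(triethylsilyloxy)cyclopent-2-en-1-yl]-1-(triisopropylsilyloxy)propyl}oxolan-2-one | O=C1/C(=C/S(=O)(=O)c2ccccc2)C[C@H](O1)[C@H](O[Si](C(C)C)(C(C)C)C(C)C)C(C)(C)C1(O[Si](CC)(CC)CC)C=C(C)CC1 | intermediate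
19 | (3E,5S)-5-[(1R)-2-methyl-2-(3-methylcyclopenta-1,3-dien-1-yl)-1-(triisopropylsilyloxy)propyl]-3-[(phenylsulfonyl)methylene]oxolan-2-one (not isolated) | O=C1/C(=C/S(=O)(=O)c2ccccc2)C[C@H](O1)[C@H](O[Si](C(C)C)(C(C)C)C(C)C)C(C)(C)C1=CC(C)=CC1 | intermediate
20 | norbornene lactone sulfone: ring A fused at C1–C6, lactone C15(=O)–O–C3, C15 exo and C2 endo at C1, PhSO2 endo at C9, C10(Me)=C11, C4–OSi(iPr)3 | O=C5[C@]12C[C@H](O5)[C@H](O[Si](C(C)C)(C(C)C)C(C)C)C(C)(C)[C@]13C[C@@H](C(C)=C3)[C@H]2S(=O)(=O)c2ccccc2 | intermediate
21 | exo-10,11-epoxide of 20 (key-step precursor) | O=C5[C@]12C[C@H](O5)[C@H](O[Si](C(C)C)(C(C)C)C(C)C)C(C)(C)[C@]13C[C@@H]([C@@]4(C)O[C@@H]34)[C@H]2S(=O)(=O)c2ccccc2 | intermediate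
22 | nortricyclanol lactone sulfone: cyclopropane C8–C9–C10, PhSO2 on C9, C11–OH, lactone C15(=O)–O–C3, C4–OSi(iPr)3 (key-step product) | O=C5[C@]12C[C@H](O5)[C@H](O[Si](C(C)C)(C(C)C)C(C)C)C(C)(C)[C@]13C[C@@H]1[C@@]2(S(=O)(=O)c2ccccc2)[C@]1(C)[C@H]3O | intermediate
23 | C3,C11,C15-triol C9-sulfone with C4–OSi(iPr)3 | OC[C@]12C[C@H](O)[C@H](O[Si](C(C)C)(C(C)C)C(C)C)C(C)(C)[C@]13C[C@@H]1[C@@]2(S(=O)(=O)c2ccccc2)[C@]1(C)[C@H]3O | intermediate
24 | C3,C11,C15-triol with C4–OSi(iPr)3 (C9–H) | OC[C@]12C[C@H](O)[C@H](O[Si](C(C)C)(C(C)C)C(C)C)C(C)(C)[C@]13C[C@@H]1[C@H]2[C@]1(C)[C@H]3O | intermediate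
25 | C3,C4,C11,C15-tetraol | OC[C@]12C[C@H](O)[C@H](O)C(C)(C)[C@]13C[C@@H]1[C@H]2[C@]1(C)[C@H]3O | intermediate
26 | C3,C4-cyclic methyl orthoacetate of 25 (not isolated; orthoester carbon undefined) | OC[C@]12C[C@H](OC(C)(OC)O4)[C@H]4C(C)(C)[C@]13C[C@@H]1[C@H]2[C@]1(C)[C@H]3O | intermediate
27 | C11,C15-diacetate of 26 (not isolated) | CC(=O)OC[C@]12C[C@H](OC(C)(OC)O4)[C@H]4C(C)(C)[C@]13C[C@@H]1[C@H]2[C@]1(C)[C@H]3OC(C)=O | intermediate
28 | CNP0197219.1 | CC(=O)OC[C@]12C[C@H](OC(C)=O)[C@H](O)C(C)(C)[C@]13C[C@@H]1[C@H]2[C@]1(C)[C@H]3OC(C)=O | target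

## Step count and risks

Total step count: 15. Longest linear sequence: 15 steps (the route is linear from 1 and 2).

The three steps most likely to fail:

**Step 11 (key step).** The amide base or the newly formed C11 alkoxide may attack the bridged lactone, or base-induced isomerisation of the epoxide to an allylic alcohol may compete with ring closure. The fallback removes the lactone before the carbanion is generated. It sets out from 21: LiBH4 (THF, 0 → 20 °C) should reduce the lactone without opening the hindered epoxide to the epoxy diol sulfone F1. Et3SiOTf/2,6-lutidine would give the bis(triethylsilyl) ether F2. LiN(iPr)2 (THF, −78 → 0 °C) would then close the cyclopropane to the bis-silylated nortricyclanol F3. HF·pyridine (THF, 0 °C) would remove the two triethylsilyl groups, and the sequence comes back to the route at 23.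

**Step 9.** Ionisation of the tertiary allylic ether by acid may be diverted before the diene is trapped: cationic rearrangement next to the quaternary C5, loss of the C4 silyl group or acid-promoted oligomerisation of the diene. The fallback makes the diene under neutral conditions. It sets out from 18: HF·pyridine (THF, 0 °C) should remove only the triethylsilyl group to give the tertiary allylic alcohol F4. Burgess reagent (PhMe, 50 °C) would dehydrate it by syn elimination of the sulfamate to diene 19, which on dilution and heating to 110 °C comes back to the route at 20.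

**Step 4.** Oxygen transfer to the vinyl group of the neopentyl-type carbinol 8 may be too slow or not selective enough. The fallback sets both stereocentres on a primary allylic alcohol instead. It sets out from 6: Wittig reaction with Ph3P=CHCO2Et (PhMe, 80 °C) would give the (E)-enoate F5, and iBu2AlH the (E)-allylic alcohol F6. Sharpless epoxidation with D-(−)-diethyl tartrate would give the (2R,3R)-epoxy alcohol F7. Tf2O/2,6-lutidine followed by the lithium enolate of methyl acetate (THF, −78 °C) would give the epoxy ester F8. LiOH and then acidification to pH 4 would let the carboxylic acid open the epoxide at C3 with inversion (5-exo) to the hydroxy lactone F9. iPr3SiOTf/2,6-lutidine then comes back to the route at 13.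

## Further compounds

F1 | step 11 | epoxy diol sulfone (C3–OH, C15–OH, exo-10,11-epoxide, C4–OSi(iPr)3) | OC[C@]12C[C@H](O)[C@H](O[Si](C(C)C)(C(C)C)C(C)C)C(C)(C)[C@]13C[C@@H]([C@@]4(C)O[C@@H]34)[C@H]2S(=O)(=O)c2ccccc2
F2 | step 11 | C3,C15-bis(triethylsilyl) ether of F1 | CC[Si](CC)(CC)OC[C@]12C[C@H](O[Si](CC)(CC)CC)[C@H](O[Si](C(C)C)(C(C)C)C(C)C)C(C)(C)[C@]13C[C@@H]([C@@]4(C)O[C@@H]34)[C@H]2S(=O)(=O)c2ccccc2
F3 | step 11 | C3,C15-bis(triethylsilyl) ether of nortricyclanol 23 | CC[Si](CC)(CC)OC[C@]12C[C@H](O[Si](CC)(CC)CC)[C@H](O[Si](C(C)C)(C(C)C)C(C)C)C(C)(C)[C@]13C[C@@H]1[C@@]2(S(=O)(=O)c2ccccc2)[C@]1(C)[C@H]3O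
F4 | step 9 | tertiary allylic alcohol from 18 (triethylsilyl group removed) | O=C1/C(=C/S(=O)(=O)c2ccccc2)C[C@H](O1)[C@H](O[Si](C(C)C)(C(C)C)C(C)C)C(C)(C)C1(O)C=C(C)CC1
F5 | step 4 | ethyl (2E)-4-methyl-4-[3-methyl-1-(triethylsilyloxy)cyclopent-2-en-1-yl]pent-2-enoate | CCOC(=O)/C=C/C(C)(C)C1(O[Si](CC)(CC)CC)C=C(C)CC1
F6 | step 4 | (2E)-4-methyl-4-[3-methyl-1-(triethylsilyloxy)cyclopent-2-en-1-yl]pent-2-en-1-ol | OC/C=C/C(C)(C)C1(O[Si](CC)(CC)CC)C=C(C)CC1
F7 | step 4 | [(2R,3R)-3-{2-[3-methyl-1-(triethylsilyloxy)cyclopent-2-en-1-yl]propan-2-yl}oxiran-2-yl]methanol | OC[C@@H](O1)[C@H]1C(C)(C)C1(O[Si](CC)(CC)CC)C=C(C)CC1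
F8 | step 4 | methyl 3-[(2R,3R)-3-{2-[3-methyl-1-(triethylsilyloxy)cyclopent-2-en-1-yl]propan-2-yl}oxiran-2-yl]propanoate | COC(=O)CC[C@@H](O1)[C@H]1C(C)(C)C1(O[Si](CC)(CC)CC)C=C(C)CC1
F9 | step 4 | (5S)-5-{(1R)-1-hydroxy-2-methyl-2-[3-methyl-1-(triethylsilyloxy)cyclopent-2-en-1-yl]propyl}oxolan-2-one | O=C1CC[C@H](O1)[C@H](O)C(C)(C)C1(O[Si](CC)(CC)CC)C=C(C)CC1
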